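Ring B, the 4-alkylphenol, is treated as a dehydrogenated 4-alkylcyclohex-2-enone. Its para carbon (bonded to chain carbon C9) and one meta carbon are the α-carbon and the formyl carbon of an aldehyde; the hydroxyl-bearing carbon, both ortho carbons and the other meta carbon come from but-3-en-2-one. One amine-mediated Michael–aldol annulation therefore makes two ring B carbon–carbon bonds and closes the carbocycle on a substrate that already carries ring A, both methyl ethers and the aryl ketone. The precursor is the linear keto aldehyde 11-(2,6-dimethoxyphenyl)-11-oxoundecanal, built from 1,3-dimethoxybenzene and undec-10-enal; Pd(O2CCF3)2-catalysed aerobic dehydrogenation then gives the phenol.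

Key step: step 4

Remark on the chemistry: ring A is the 2,6-dimethoxyphenyl ring, ring B the 4-hydroxyphenyl ring, and the chain runs from C1 (ketone) to C9 (on ring B). The alkene is hydroborated while C1 is still a carbinol, because boranes also reduce ketones, and both alcohols are then oxidised in one operation.

Step 1
Reactants: 1 1,3-dimethoxybenzene; 2 undec-10-enal
Product: 4 1-(2,6-dimethoxyphenyl)undec-10-en-1-ol (racemic), via 2-lithio-1,3-dimethoxybenzene 3 (not isolated)
Conditions: nBuLi, THF, 0 °C to rt; then 2, −78 to 0 °C; H2O
Reagents that add atoms: none
Why: Directed ortho-lithiation of 1 at C2, the position flanked by both methoxy groups, gives aryllithium 3, whose 1,2-addition to the aldehyde of 2 at low temperature should outpace enolisation; the new carbinol stereocentre is formed without control (racemic) and is removed by oxidation in step 3.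

Step 2
Reactants: 4 1-(2,6-dimethoxyphenyl)undec-10-en-1-ol
Product: 6 1-(2,6-dimethoxyphenyl)undecane-1,11-diol (racemic), via B-alkyl-9-BBN adduct 5 (not isolated)
Conditions: 9-BBN (2.5 equiv), THF, 0 °C to rt; then aq. NaOH, H2O2, 0 °C to rt
Reagents that add atoms: hydrogen peroxide, OO
Why: Anti-Markovnikov hydroboration of the terminal alkene with the bulky dialkylborane puts boron on the terminal carbon and oxidation with retention gives the primary alcohol; no ketone is present to compete for the borane, any O-borylation of the carbinol is undone in the alkaline peroxide work-up, and no new stereocentre is formed.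

Step 3
Reactants: 6 1-(2,6-dimethoxyphenyl)undecane-1,11-diol
Product: 7 11-(2,6-dimethoxyphenyl)-11-oxoundecanal
Conditions: Dess–Martin periodinane (2.6 equiv), pyridine, CH2Cl2, 0 °C to rt
Reagents that add atoms: none
Why: Dess–Martin oxidation should convert the hindered benzylic carbinol to the aryl ketone and the primary alcohol to the aldehyde in one buffered, near-neutral operation without over-oxidation, and it erases the racemic carbinol centre.

Step 4
Reactants: 7 11-(2,6-dimethoxyphenyl)-11-oxoundecanal; 8 but-3-en-2-one
Product: 11 4-[9-(2,6-dimethoxyphenyl)-9-oxononyl]cyclohex-2-en-1-one (racemic), via Michael adduct 9 (not isolated), via ketol 10 (not isolated)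
Conditions: Et2NH (0.3 equiv), 8 (1.5 equiv), THF, rt; concentrate; then 0.1 M aq. KOH, nBu4NOH (cat.), THF/Et2O, reflux
Reagents that add atoms: none
Why: Diethylamine condenses reversibly with the formyl group of 7 to an enamine whose nucleophilic carbon (C2 of the undecanal chain) adds to the terminal CH2 of 8, and hydrolysis of the resulting iminium ion returns the amine and leaves keto aldehyde 9; aqueous KOH then converts the methyl ketone into its enolate, which attacks the formyl carbon to give ketol 10, and loss of water gives the conjugated enone 11. The closest known reaction type is the amine-catalysed Michael addition of aldehydes to vinyl ketones followed by intramolecular aldol condensation, the enamine (Stork) variant of the Robinson annulation that is the standard entry to 4-alkylcyclohex-2-enones. The ring closes by a 6-(enolendo)-exo-trig aldol, so that the two new bonds are C4–C5 and C2–C3 of the cyclohexenone. C4 is formed as a racemate and needs no control because it becomes an aromatic carbon in step 5, and the carbinol carbon of 10 disappears on dehydration. The step needs chemoselectivity between the two carbonyl groups, which is secured because only the unhindered aldehyde forms an enamine while the di-ortho-methoxy aryl ketone is shielded and twisted, and it needs a single mode of cyclisation, which is secured because any other aldol within 9 would close a four-membered ring or a macrocycle; a second Michael addition is held back because the α-branched aldehyde 9 forms its enamine far more slowly than 7.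

Step 5
Reactants: 11 4-[9-(2,6-dimethoxyphenyl)-9-oxononyl]cyclohex-2-en-1-one
Product: 12 1-(2,6-dimethoxyphenyl)-9-(4-hydroxyphenyl)nonan-1-one
Conditions: Pd(O2CCF3)2 (5 mol %), 2-(dimethylamino)pyridine (10 mol %), TsOH·H2O (20 mol %), O2 (1 atm), DMSO, 80 °C
Reagents that add atoms: none
Why: Aerobic palladium-catalysed dehydrogenation of a cyclohexenone proceeds by palladium enolate formation and β-hydride elimination to the cross-conjugated dienone, which tautomerises to the phenol while O2 returns zerovalent palladium to divalent palladium; the acyclic aryl ketone, the methyl ethers and the saturated chain should be untouched, and the free phenol appears without any protecting group.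

Compound list
1 | 1,3-dimethoxybenzene | COc1cccc(OC)c1 | starting material
2 | undec-10-enal | C=CCCCCCCCCC=O | starting material
3 | 2-lithio-1,3-dimethoxybenzene | COc1cccc(OC)c1[Li] | intermediate
4 | 1-(2,6-dimethoxyphenyl)undec-10-en-1-ol (racemic) | COc1cccc(OC)c1C(O)CCCCCCCCC=C | intermediate
5 | 9-[11-(2,6-dimethoxyphenyl)-11-hydroxyundecyl]-9-borabicyclo[3.3.1]nonane (racemic) | COc1cccc(OC)c1C(O)CCCCCCCCCCB1C2CCCC1CCC2 | intermediate
6 | 1-(2,6-dimethoxyphenyl)undecane-1,11-diol (racemic) | COc1cccc(OC)c1C(O)CCCCCCCCCCO | intermediate
7 | 11-(2,6-dimethoxyphenyl)-11-oxoundecanal | COc1cccc(OC)c1C(=O)CCCCCCCCCC=O | intermediate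
8 | but-3-en-2-one | CC(=O)C=C | starting material
9 | 11-(2,6-dimethoxyphenyl)-11-oxo-2-(3-oxobutyl)undecanal (racemic) | COc1cccc(OC)c1C(=O)CCCCCCCCC(C=O)CCC(C)=O | intermediate
10 | 4-[9-(2,6-dimethoxyphenyl)-9-oxononyl]-3-hydroxycyclohexan-1-one (racemic, mixture of diastereomers) | COc1cccc(OC)c1C(=O)CCCCCCCCC1CCC(=O)CC1O | intermediate
11 | 4-[9-(2,6-dimethoxyphenyl)-9-oxononyl]cyclohex-2-en-1-one (racemic) | COc1cccc(OC)c1C(=O)CCCCCCCCC1CCC(=O)C=C1 | intermediate
12 | 1-(2,6-dimethoxyphenyl)-9-(4-hydroxyphenyl)nonan-1-one | COc1cccc(OC)c1C(=O)CCCCCCCCc1ccc(O)cc1 | target

Total step count: 5
Longest linear sequence: 5 steps (2 → 4 → 6 → 7 → 11 → 12)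

Steps most likely to fail

Step 4. The enamine of 7 may condense with a second molecule of 7 (self-aldol), or the enone may oligomerise faster than the cross Michael addition takes place. The fallback sets out from 7 and returns to the route at 11, and it reverses the polarity of the annulation. α-Methylenation of 7 with aqueous formaldehyde and catalytic pyrrolidine/propionic acid in iPrOH at 45 °C should give 11-(2,6-dimethoxyphenyl)-2-methylidene-11-oxoundecanal F1. Base-catalysed Michael addition of tert-butyl acetoacetate (catalytic DBU, CH2Cl2, 0 °C to rt) to the methylidene carbon of this 2-alkylacrolein should give tert-butyl 2-acetyl-13-(2,6-dimethoxyphenyl)-4-formyl-13-oxotridecanoate F2. Heating F2 with TsOH in toluene at 80 °C should bring about aldol condensation of the acetyl methyl group onto the formyl carbon, cleavage of the tert-butyl ester and decarboxylation, which gives 11.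

Step 5. The dehydrogenation may stall when the catalyst aggregates to inactive metal, or oxidation may spread to the position next to the aryl ketone or to the electron-rich phenol. The fallback sets out from 11 and returns at 12. It replaces the catalytic aerobic process by a stoichiometric quinone dehydrogenation: DDQ (about one equivalent) with catalytic TsOH in 1,4-dioxane at reflux. The acid generates the dienol, the quinone abstracts hydride, and the resulting dienone tautomerises to the phenol. The quinone is kept near one equivalent because an excess could oxidise the benzylic position of the product phenol. No new compound is isolated on this path (F0).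

Step 3. Oxidation of the hindered, twisted benzylic carbinol may be slow while the newly formed aldehyde is left exposed, or the electron-rich benzylic alcohol may ionise under the acid released. The fallback sets out from 6 and returns at 7, and it addresses each alcohol with a reagent specific to its class. Activated MnO2 in CH2Cl2 at rt should oxidise only the benzylic carbinol and give 1-(2,6-dimethoxyphenyl)-11-hydroxyundecan-1-one F3. TEMPO (catalytic) with PhI(OAc)2 in CH2Cl2 should then oxidise the primary alcohol to the aldehyde 7 under neutral conditions.

Further compounds
F1 | step 4 | 11-(2,6-dimethoxyphenyl)-2-methylidene-11-oxoundecanal | COc1cccc(OC)c1C(=O)CCCCCCCCC(=C)C=O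
F2 | step 4 | tert-butyl 2-acetyl-13-(2,6-dimethoxyphenyl)-4-formyl-13-oxotridecanoate (mixture of diastereomers) | COc1cccc(OC)c1C(=O)CCCCCCCCC(C=O)CC(C(C)=O)C(=O)OC(C)(C)C
F0 | step 5 | none | none
F3 | step 3 | 1-(2,6-dimethoxyphenyl)-11-hydroxyundecan-1-one | COc1cccc(OC)c1C(=O)CCCCCCCCCCO
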